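Remark (assumption and labels): the SMILES is taken at face value, so the two halves have the same sense at C6/C6′ but opposite configuration at the isopropyl carbon C7/C7′. Atoms carry 2,3-seco-cadinane locants: half B (alcohol half) has C1 (ring fusion, bears lactone C2=O), C3 (OCH2), C4 (bears C15 acid), C5 (=CH), C6 (ring fusion), C7 (CH-iPr), C8, C9, C10 (C-OH) and C14 (CH2O); half A (acyl half) carries primes.

## The problem

1. The target is an ester of two seco-cadinane units: the acrylic acid C15′ of half A acylates the primary C14 hydroxyl of half B, next to the tertiary C10 carbinol.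
2. Half B is a cyclohexane (C1, C6, C7, C8, C9, C10) cis-fused through C1–C6 to a seven-membered unsaturated lactone (C1, C2, O, C3, C4, C5, C6). Its four contiguous stereocentres (C10, C1, C6, C7) carry the C10 hydroxyl, C2 and C5 on one face and the isopropyl group on the other.
3. C7 can control C6, but C1 and C10 cannot be set by additions anti to their neighbours, because each new bond must go to the more hindered face. C1 is also α to the lactone carbonyl and β to the tertiary hydroxyl (epimerisation, retro-aldol, dehydration), and a free C14 hydroxyl could translactonise.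
4. Half A is a 3-substituted p-menth-1-en-7-ol with the contra-thermodynamic 6′,7′-cis relationship and the opposite configuration at the isopropyl carbon, so the halves cannot share one chiral precursor.
5. Both halves contain an (E)-2-(oxymethyl)acrylate unit, free in A and lactonised in B; the allylic alcohols, acrylates and the β-hydroxy lactone rule out strong acid or base late in the route.
6. The feature that the plan uses: in half B, C1 and C6 each bear exactly one exocyclic carbon (C2, C5) on the same face and lie α and β to C10, a carbinol carbon at the ketone oxidation level. Joining C2 to C5 in the mind gives a cis-fused cyclobutane (C1, C2, C5, C6) on a 4-isopropylcyclohexanone, the retron of an enone–allene [2+2] photocycloaddition. The 1,4-relationship of C2 (carboxyl) and C5 (sp2 CH) across O–C3–C4 lets the four-membered ring stand in for the seven-membered one.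

## Retrosynthesis

**33 ← 32.** The C15 acid is masked as a tert-butyl ester until the end, so that only one carboxylate is present when the halves are joined.

**32 ← 31 + 17.** The C14–O ester bond is cut, and the C10 hydroxyl and C14 oxygen are read as the two ends of a spiro-oxirane. Compared with acylating a diol, this needs no acyl activation, so the two primary allylic hydroxyls of acid 31 stay unprotected, and C10 becomes an oxirane stereocentre that can be made from a ketone. The forward reaction must open a 2,2-disubstituted oxirane at its CH2 terminus with a carboxylate.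

**17 ← 11 + 15.** The O–C3 and C4=C5 bonds of the oxepinone are cut together. The precursor is the cis acid–aldehyde 11 plus the three-carbon phosphonoacrylate 15. The ring fixes the alkene geometry and C15 arrives as its tert-butyl ester. The forward step is an oxa-Michael/intramolecular olefination.

**11 ← 9 ← 8 ← 7.** C2 and C5 are reconnected. Acid–aldehyde 11 is the ozonolysis product of the silyl enol ether 10 of cyclobutanone 9; 9 comes from methylidene 8 by ozonolysis; oxirane 8 comes from ketone 7 by sulfur-ylide methylenation. The cyclobutane enforces the C1/C6 cis fusion and its convex face sets C10. C10 must stop being a ketone before C2 becomes a carbonyl, otherwise C1 would sit in a 1,3-dicarbonyl.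

**7 ← 4 + 5 (key step).** Both cyclobutane bonds (C1–C2, C6–C5) are cut. The precursors are the nine-carbon enone 4 and allene 5. The forward photocycloaddition must be head-to-head and anti to the isopropyl group.

**4 ← 3 ← 1 + 2.** Cryptone is opened to the keto aldehyde 3, an organocatalytic Michael adduct of isovaleraldehyde 1 and methyl vinyl ketone 2. The mirror-image catalyst gives 18 and 19 for half A.

**31 ← 30 ← 29.** Acid 31 comes from ester 29 by removal of the methoxymethyl group (30) and saponification.

**29 ← 24 + 27.** The C5′–C6′ bond is cut (and C4′=C5′ through loss of nitrous acid from 28). A carbon placed cis to the isopropyl group cannot come from steric control, so it is put in by allylic substitution with net retention. The leaving group in 24 is cis because hydride attacked anti to the isopropyl group. Nitro ester 27 acts as a β-acrylate anion equivalent.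

**24 ← 23 ← 22 ← 21 ← 19 + 20.** The carbonate comes from the cis alcohol 23, this from enone 22 by reduction, and 22 from cryptone 19 by 1,2-addition of the C14′ unit (stannane 20) and oxidative 1,3-transposition of 21.

**Reagents.** 15 ← 12 + 13 (via 14); 27 ← 25 + 13 (via 26).

## Roads not taken

**Alternative 1:** the most obvious plan cuts the C14–O ester (acylation of a half-B diol by an activated, hydroxyl-protected half-A acid) and the C4=C5 bond (ring-closing metathesis). The cyclohexane would come from conjugate addition of a vinyl cuprate to 4 with C-acylation of the enolate by a 2-(hydroxymethyl)acrylate-derived acyl donor. The forward key step is ring closure with the second-generation Grubbs catalyst to the β-keto lactone A1. In A1, C1 lies between two carbonyls, so its configuration is lost by enolisation and the cis fusion is not secured. A 1,3-dicarbonyl also resists ylide or organometallic addition at C10, and the acylation forces protection of half A. The chosen plan sets C1 kinetically in a ring that cannot epimerise and never has C10 and C2 as carbonyls at the same time.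

**Alternative 2:** a bio-inspired plan would cut C2–O only. A Diels–Alder reaction of 4 with an oxygenated diene and adjustment would give the cis-fused cadinane-type β,γ-unsaturated ketone A2, and a Baeyer–Villiger oxidation would insert oxygen between C2 and C3. The Diels–Alder step gives the right C1/C6/C7 relationship, but the insertion needs the allylic CH2 (C3, deactivated by the acrylate) to migrate in preference to the secondary C1, which cannot be defended. The β,γ-enone is also prone to conjugation, and several redox steps are needed to place the ketone and the C4=C5 bond. The chosen plan cuts the C2–C5 bond of a cyclobutane instead, where regiochemistry is fixed by enolisation towards a CH2.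

**Alternative 3:** an intramolecular nitrile oxide cycloaddition from a nitroethyl-acrylate side chain on C6 onto a C10=C1 double bond would give isoxazoline A3, placing the C10 oxygen and C2 syn and cis to C5 in one step. The stereochemical logic is sound, but the run-up is long (conjugate addition, enol triflate chemistry, side-chain construction with a nitro group). The ring formed must be cut again at C2–C3, which brings back the migration problem of Alternative 2 or three extra steps. The chosen [2+2] reaches the same cis triad from a nine-carbon enone and allene.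

Key step: step 3

## Steps

Step 1
Reactants: 1 3-methylbutanal; 2 but-3-en-2-one
Product: 3 (2S)-5-oxo-2-(propan-2-yl)hexanal
Conditions: (S)-α,α-diphenylprolinol trimethylsilyl ether (5 mol %), ethyl 3,4-dihydroxybenzoate (20 mol %), neat, 4 °C
Reagents that add atoms: none
Why: Enamine-catalysed Michael addition of the aldehyde to the enone; the enamine should be attacked on the face remote from the diaryl(silyloxy)methyl group, which sets the isopropyl-bearing carbon (later C7) as S.

Step 2
Reactants: 3 (2S)-5-oxo-2-(propan-2-yl)hexanal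
Product: 4 (4S)-4-(propan-2-yl)cyclohex-2-en-1-one
Conditions: KOH (0.1 M aq.), Bu4NOH (cat.), Et2O/THF, reflux
Reagents that add atoms: none
Why: Intramolecular aldol condensation of the methyl ketone onto the aldehyde; the stereocentre ends as the γ-carbon of the enone and should survive the brief basic treatment.

Step 3
Reactants: 4 (4S)-4-(propan-2-yl)cyclohex-2-en-1-one; 5 propa-1,2-diene
Product: 7 (1R,5S,6S)-8-methylidene-5-(propan-2-yl)bicyclo[4.2.0]octan-2-one, via trans-fused photoadduct 6 (not isolated)
Conditions: 5 (excess), THF, −78 °C, hν (Hg lamp, Pyrex filter); then basic Al2O3, Et2O, rt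
Reagents that add atoms: none
Why: Enone–allene [2+2] photocycloaddition: excitation and intersystem crossing give the triplet enone, which adds to ground-state allene stepwise, first at C6 and then by closure at C1. The closest known reaction type is the head-to-head photocycloaddition of allene to 4-alkylcyclohex-2-enones, which puts the sp carbon on the α-carbon and leaves an exocyclic methylidene β,γ to the ketone. The cyclobutane (C1, C2, C5, C6) is closed in the [2+2] mode, with C6–C5 and C1–C2 formed across one face of the enone double bond. C6 is controlled by the adjacent C7: allene should approach the face of the twisted triplet opposite the isopropyl group, so that C5 ends trans to it. C1 is controlled by ring strain: only the cis-fused bicyclo[4.2.0]octanone is stable, and any trans-fused isomer 6 is epimerised at the enolisable C1 on basic Al2O3. The step needs head-to-head regiochemistry, secured by the usual orientation of allene, and anti facial selectivity, secured only by C7 and therefore the main stereochemical risk. The product holds C2 as a masked ketone and C5 as a CH2 group, differentiated for the two later cuts, and its convex face will direct the C10 oxirane.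

Step 4
Reactants: 7 (1R,5S,6S)-8-methylidene-5-(propan-2-yl)bicyclo[4.2.0]octan-2-one
Product: 8 (1R,2R,5S,6S)-8-methylidene-5-(propan-2-yl)spiro[bicyclo[4.2.0]octane-2,2'-oxirane]
Conditions: Me3S+ I−, KN(SiMe3)2, THF, −10 → 0 °C
Reagents that add atoms: trimethylsulfonium iodide, C[S+](C)C.[I-]
Why: Corey–Chaykovsky epoxidation: the sulfonium ylide should add irreversibly to the ketone from the convex (axial) face, anti to the axial C1–C2 cyclobutane bond, so that C14 is delivered trans and the oxirane oxygen cis to C2, the C10 configuration of the target.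

Step 5
Reactants: 8 (1R,2R,5S,6S)-8-methylidene-5-(propan-2-yl)spiro[bicyclo[4.2.0]octane-2,2'-oxirane]
Product: 9 (1S,2R,5S,6S)-5-(propan-2-yl)spiro[bicyclo[4.2.0]octane-2,2'-oxiran]-8-one
Conditions: O3, CH2Cl2, −78 °C; then Me2S
Reagents that add atoms: ozone, [O-][O+]=O
Why: Ozonolysis of the 1,1-disubstituted exocyclic alkene unmasks the cyclobutanone (C2=O); the oxirane is inert to ozone and, with C10 no longer a ketone, no 1,3-diketone can form.

Step 6
Reactants: 9 (1S,2R,5S,6S)-5-(propan-2-yl)spiro[bicyclo[4.2.0]octane-2,2'-oxiran]-8-one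
Product: 11 (3R,4S,5S,6S)-5-formyl-6-(propan-2-yl)-1-oxaspiro[2.5]octane-4-carboxylic acid, via trimethylsilyl enol ether 10 (not isolated)
Conditions: LiN(iPr)2, Me3SiCl (in situ quench), THF, −78 °C; then O3, CH2Cl2, −78 °C; Me2S; aq. pH 4 buffer
Reagents that add atoms: ozone, [O-][O+]=O
Why: Kinetic deprotonation should occur at the unhindered C5H2 (a C1 enolate would put a double bond at the strained ring fusion) and is trapped as the silyl enol ether; ozonolysis of this electron-rich C2=C5 bond opens the four-membered ring and releases C2 as the acid and C5 as the aldehyde, cis on the cyclohexane.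

Step 7
Reactants: 12 tert-butyl 2-(diethoxyphosphoryl)acetate; 13 formaldehyde (as paraformaldehyde)
Product: 15 tert-butyl 2-(diethoxyphosphoryl)prop-2-enoate, via hydroxymethyl phosphonate 14 (not isolated)
Conditions: piperidine (cat.), MeOH, reflux; then TsOH (cat.), toluene, reflux (−H2O)
Reagents that add atoms: none
Why: Knoevenagel-type hydroxymethylation of the phosphonoacetate and acid-catalysed dehydration, the standard route to 2-phosphonoacrylates.

Step 8
Reactants: 11 (3R,4S,5S,6S)-5-formyl-6-(propan-2-yl)-1-oxaspiro[2.5]octane-4-carboxylic acid; 15 tert-butyl 2-(diethoxyphosphoryl)prop-2-enoate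
Product: 17 tert-butyl (5aR,6S,9R,9aS)-1-oxo-6-(propan-2-yl)-3,5a,6,7,8,9a-hexahydro-1H-spiro[2-benzoxepine-9,2'-oxirane]-4-carboxylate, via oxa-Michael adduct 16 (not isolated)
Conditions: Cs2CO3 (1.05 equiv), 15 (1.2 equiv), MeCN/THF, 0 °C → rt, high dilution
Reagents that add atoms: none
Why: Proposed new method: the cesium carboxylate of 11 should add reversibly to the doubly activated alkene of 15 to give the phosphonate-stabilised carbanion 16, held seven atoms from the cis aldehyde; irreversible intramolecular Horner–Wadsworth–Emmons olefination then forms C4=C5 inside the ring, which dictates the alkene geometry; the closest known reaction type is the Michael addition/intramolecular Horner–Wadsworth–Emmons annulation of 2-(dialkoxyphosphoryl)acrylates with hydroxy-, mercapto- or nitro-substituted aldehydes and ketones, which gives five- and six-membered rings.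

Step 9
Reactants: 1 3-methylbutanal; 2 but-3-en-2-one
Product: 18 (2R)-5-oxo-2-(propan-2-yl)hexanal
Conditions: (R)-α,α-diphenylprolinol trimethylsilyl ether (5 mol %), ethyl 3,4-dihydroxybenzoate (20 mol %), neat, 4 °C
Reagents that add atoms: none
Why: Same enamine Michael addition as step 1 with the mirror-image catalyst, giving the antipode needed for C7′.

Step 10
Reactants: 18 (2R)-5-oxo-2-(propan-2-yl)hexanal
Product: 19 (4R)-4-(propan-2-yl)cyclohex-2-en-1-one
Conditions: KOH (0.1 M aq.), Bu4NOH (cat.), Et2O/THF, reflux
Reagents that add atoms: none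
Why: Intramolecular aldol condensation as in step 2.

Step 11
Reactants: 19 (4R)-4-(propan-2-yl)cyclohex-2-en-1-one; 20 tributyl[(methoxymethoxy)methyl]stannane
Product: 21 (4R)-1-[(methoxymethoxy)methyl]-4-(propan-2-yl)cyclohex-2-en-1-ol (both C1 epimers)
Conditions: 20, n-BuLi, THF, −78 °C; then 19; H2O
Reagents that add atoms: none
Why: Tin–lithium exchange gives the α-alkoxymethyllithium, which adds 1,2 to the enone and brings in C14′; the epimer ratio at the carbinol does not matter because the next step destroys this stereocentre.

Step 12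
Reactants: 21 (4R)-1-[(methoxymethoxy)methyl]-4-(propan-2-yl)cyclohex-2-en-1-ol
Product: 22 (6R)-3-[(methoxymethoxy)methyl]-6-(propan-2-yl)cyclohex-2-en-1-one
Conditions: pyridinium chlorochromate (C5H5NH)[CrO3Cl], NaOAc, 4 Å MS, CH2Cl2, rt
Reagents that add atoms: pyridinium chlorochromate, [O-][Cr](=O)(=O)Cl.c1cc[nH+]cc1
Why: Babler–Dauben oxidative 1,3-transposition: the chromate ester of the tertiary allylic alcohol undergoes a [3,3] shift and oxidation to the transposed enone; C7′ becomes α to the ketone, hence the buffer.

Step 13
Reactants: 22 (6R)-3-[(methoxymethoxy)methyl]-6-(propan-2-yl)cyclohex-2-en-1-one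
Product: 23 (1S,6R)-3-[(methoxymethoxy)methyl]-6-(propan-2-yl)cyclohex-2-en-1-ol
Conditions: LiBH(s-Bu)3, THF, −78 °C; then aq. NaOH
Reagents that add atoms: none
Why: 1,2-Reduction of the β,β-disubstituted enone by the bulky borohydride; hydride should attack C6′ anti to the adjacent isopropyl group, so the hydroxyl ends cis to it.

Step 14
Reactants: 23 (1S,6R)-3-[(methoxymethoxy)methyl]-6-(propan-2-yl)cyclohex-2-en-1-ol
Product: 24 (1S,6R)-3-[(methoxymethoxy)methyl]-6-(propan-2-yl)cyclohex-2-en-1-yl methyl carbonate
Conditions: ClCO2Me, pyridine, DMAP (cat.), CH2Cl2, 0 °C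
Reagents that add atoms: methyl chloroformate, COC(=O)Cl
Why: O-Acylation with retention gives the allylic carbonate, whose ionisation releases the methoxide that will deprotonate the pronucleophile in step 16.

Step 15
Reactants: 25 methyl 3-nitropropanoate; 13 formaldehyde (cracked monomer)
Product: 27 methyl 2-(hydroxymethyl)-3-nitropropanoate, via dilithio dianion 26 (not isolated)
Conditions: LiN(iPr)2 (2.1 equiv), THF/DMPU, −78 °C; then 13; AcOH
Reagents that add atoms: none
Why: The doubly deprotonated nitro ester reacts with electrophiles at the carbon α to the ester, its more reactive site, so formaldehyde gives the 2-hydroxymethyl compound; this is known chemistry of that dianion.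

Step 16
Reactants: 24 (1S,6R)-3-[(methoxymethoxy)methyl]-6-(propan-2-yl)cyclohex-2-en-1-yl methyl carbonate; 27 methyl 2-(hydroxymethyl)-3-nitropropanoate
Product: 29 methyl (2E)-2-(hydroxymethyl)-3-{(1S,6R)-3-[(methoxymethoxy)methyl]-6-(propan-2-yl)cyclohex-2-en-1-yl}prop-2-enoate, via allylated nitro ester 28 (not isolated)
Conditions: Pd2(dba)3·CHCl3 (2.5 mol %), Ph2PCH2CH2PPh2 (10 mol %), THF, 40 °C; then DBU (2 equiv), rt
Reagents that add atoms: none
Why: Tsuji–Trost allylic alkylation: zerovalent palladium ionises the carbonate with inversion (metal anti to the isopropyl group) and the nitronate of 27 attacks the less substituted terminus C6′ anti to the metal, so two inversions leave C5′ cis to the isopropyl group; DBU then eliminates nitrous acid from the β-nitro ester 28 (E1cB) and should give the (E)-enoate.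

Step 17
Reactants: 29 methyl (2E)-2-(hydroxymethyl)-3-{(1S,6R)-3-[(methoxymethoxy)methyl]-6-(propan-2-yl)cyclohex-2-en-1-yl}prop-2-enoate
Product: 30 methyl (2E)-2-(hydroxymethyl)-3-[(1S,6R)-3-(hydroxymethyl)-6-(propan-2-yl)cyclohex-2-en-1-yl]prop-2-enoate
Conditions: HCl (cat.), MeOH, 40 °C
Reagents that add atoms: none
Why: Acid-catalysed transacetalisation of the methoxymethyl ether to methanol; the methyl ester is degenerate towards the solvent.

Step 18
Reactants: 30 methyl (2E)-2-(hydroxymethyl)-3-[(1S,6R)-3-(hydroxymethyl)-6-(propan-2-yl)cyclohex-2-en-1-yl]prop-2-enoate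
Product: 31 (2E)-2-(hydroxymethyl)-3-[(1S,6R)-3-(hydroxymethyl)-6-(propan-2-yl)cyclohex-2-en-1-yl]prop-2-enoic acid
Conditions: LiOH, THF/H2O, 0 °C → rt; then 1 M HCl to pH 3
Reagents that add atoms: lithium hydroxide, [Li+].[OH-]
Why: Saponification of the methyl ester; the trisubstituted enoate is hindered towards conjugate addition of hydroxide.

Step 19
Reactants: 31 (2E)-2-(hydroxymethyl)-3-[(1S,6R)-3-(hydroxymethyl)-6-(propan-2-yl)cyclohex-2-en-1-yl]prop-2-enoic acid; 17 tert-butyl (5aR,6S,9R,9aS)-1-oxo-6-(propan-2-yl)-3,5a,6,7,8,9a-hexahydro-1H-spiro[2-benzoxepine-9,2'-oxirane]-4-carboxylate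
Product: 32 tert-butyl (5aR,6S,9R,9aS)-9-hydroxy-9-({[(2E)-2-(hydroxymethyl)-3-[(1S,6R)-3-(hydroxymethyl)-6-(propan-2-yl)cyclohex-2-en-1-yl]prop-2-enoyl]oxy}methyl)-1-oxo-6-(propan-2-yl)-1,3,5a,6,7,8,9,9a-octahydro-2-benzoxepine-4-carboxylate
Conditions: 31 (1.2 equiv), Cs2CO3 (10 mol %), DMF, 70 °C
Reagents that add atoms: none
Why: SN2 opening of the 2,2-disubstituted oxirane at its CH2 terminus (C14) by the cesium carboxylate of 31, the tertiary alkoxide being reprotonated by excess acid; no acyl activation is involved, so the hydroxyls of 31 stay free, and C10 keeps the configuration of step 4 because its C–O bond is not touched.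

Step 20
Reactants: 32 tert-butyl ester of the target
Product: 33 (5aR,6S,9R,9aS)-9-hydroxy-9-({[(2E)-2-(hydroxymethyl)-3-[(1S,6R)-3-(hydroxymethyl)-6-(propan-2-yl)cyclohex-2-en-1-yl]prop-2-enoyl]oxy}methyl)-1-oxo-6-(propan-2-yl)-1,3,5a,6,7,8,9,9a-octahydro-2-benzoxepine-4-carboxylic acid (target)
Conditions: 85% aq. H3PO4, toluene, rt
Reagents that add atoms: none
Why: Acid-mediated loss of 2-methylpropene from the tert-butyl ester, under conditions chosen to spare the allylic alcohols, the β-hydroxy lactone and the two other esters.

## Compound list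

1 | 3-methylbutanal | CC(C)CC=O | starting material
2 | but-3-en-2-one | CC(=O)C=C | starting material
3 | (2S)-5-oxo-2-(propan-2-yl)hexanal | CC(=O)CC[C@@H](C(C)C)C=O | intermediate
4 | (4S)-4-(propan-2-yl)cyclohex-2-en-1-one ((S)-cryptone) | O=C1CC[C@@H](C(C)C)C=C1 | intermediate
5 | propa-1,2-diene (allene) | C=C=C | starting material
6 | (1S,5S,6S)-8-methylidene-5-(propan-2-yl)bicyclo[4.2.0]octan-2-one (trans-fused photoadduct) | O=C1CC[C@@H](C(C)C)[C@@H]2CC(=C)[C@H]21 | intermediate (not isolated)
7 | (1R,5S,6S)-8-methylidene-5-(propan-2-yl)bicyclo[4.2.0]octan-2-one (cis-fused, cyclobutane anti to isopropyl) | O=C1CC[C@@H](C(C)C)[C@@H]2CC(=C)[C@@H]21 | intermediate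
8 | (1R,2R,5S,6S)-8-methylidene-5-(propan-2-yl)spiro[bicyclo[4.2.0]octane-2,2'-oxirane] | C1O[C@@]12CC[C@@H](C(C)C)[C@@H]3CC(=C)[C@@H]32 | intermediate
9 | (1S,2R,5S,6S)-5-(propan-2-yl)spiro[bicyclo[4.2.0]octane-2,2'-oxiran]-8-one | C1O[C@@]12CC[C@@H](C(C)C)[C@@H]3CC(=O)[C@@H]32 | intermediate
10 | trimethylsilyl enol ether of 9 (cyclobutene C7=C8, 8-OSiMe3) | C1O[C@@]12CC[C@@H](C(C)C)[C@@H]3C=C(O[Si](C)(C)C)[C@@H]32 | intermediate (not isolated)
11 | (3R,4S,5S,6S)-5-formyl-6-(propan-2-yl)-1-oxaspiro[2.5]octane-4-carboxylic acid | C1O[C@@]12CC[C@@H](C(C)C)[C@H](C=O)[C@@H]2C(=O)O | intermediate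
12 | tert-butyl 2-(diethoxyphosphoryl)acetate | CCOP(=O)(OCC)CC(=O)OC(C)(C)C | starting material
13 | formaldehyde (paraformaldehyde or cracked monomer) | C=O | starting material
14 | tert-butyl 2-(diethoxyphosphoryl)-3-hydroxypropanoate | CCOP(=O)(OCC)C(CO)C(=O)OC(C)(C)C | intermediate (not isolated)
15 | tert-butyl 2-(diethoxyphosphoryl)prop-2-enoate | CCOP(=O)(OCC)C(=C)C(=O)OC(C)(C)C | intermediate
16 | oxa-Michael adduct: 3-tert-butoxy-2-(diethoxyphosphoryl)-3-oxopropyl ester of acid 11 | C1O[C@@]12CC[C@@H](C(C)C)[C@H](C=O)[C@@H]2C(=O)OCC(C(=O)OC(C)(C)C)P(=O)(OCC)OCC | intermediate (not isolated)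
17 | tert-butyl (5aR,6S,9R,9aS)-1-oxo-6-(propan-2-yl)-3,5a,6,7,8,9a-hexahydro-1H-spiro[2-benzoxepine-9,2'-oxirane]-4-carboxylate | C1O[C@@]12CC[C@@H](C(C)C)[C@@H]3C=C(C(=O)OC(C)(C)C)COC(=O)[C@@H]32 | intermediate
18 | (2R)-5-oxo-2-(propan-2-yl)hexanal | CC(=O)CC[C@H](C(C)C)C=O | intermediate
19 | (4R)-4-(propan-2-yl)cyclohex-2-en-1-one ((R)-cryptone) | CC(C)[C@H]1CCC(=O)C=C1 | intermediate
20 | tributyl[(methoxymethoxy)methyl]stannane | CCCC[Sn](CCCC)(CCCC)COCOC | starting material
21 | (4R)-1-[(methoxymethoxy)methyl]-4-(propan-2-yl)cyclohex-2-en-1-ol (both C1 epimers) | CC(C)[C@H]1CCC(O)(COCOC)C=C1 | intermediate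
22 | (6R)-3-[(methoxymethoxy)methyl]-6-(propan-2-yl)cyclohex-2-en-1-one | CC(C)[C@H]1CCC(COCOC)=CC1=O | intermediate
23 | (1S,6R)-3-[(methoxymethoxy)methyl]-6-(propan-2-yl)cyclohex-2-en-1-ol | CC(C)[C@H]1CCC(COCOC)=C[C@H]1O | intermediate
24 | (1S,6R)-3-[(methoxymethoxy)methyl]-6-(propan-2-yl)cyclohex-2-en-1-yl methyl carbonate | CC(C)[C@H]1CCC(COCOC)=C[C@H]1OC(=O)OC | intermediate
25 | methyl 3-nitropropanoate | COC(=O)CC[N+](=O)[O-] | starting material
26 | dilithium salt of doubly deprotonated methyl 3-nitropropanoate | [Li+].[Li+].COC(=O)[CH-]C=[N+]([O-])[O-] | intermediate (not isolated)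
27 | methyl 2-(hydroxymethyl)-3-nitropropanoate (racemic) | COC(=O)C(CO)C[N+](=O)[O-] | intermediate
28 | methyl 2-(hydroxymethyl)-3-{(1S,6R)-3-[(methoxymethoxy)methyl]-6-(propan-2-yl)cyclohex-2-en-1-yl}-3-nitropropanoate (diastereomers at C2 and C3) | CC(C)[C@H]1CCC(COCOC)=C[C@H]1C([N+](=O)[O-])C(CO)C(=O)OC | intermediate (not isolated)
29 | methyl (2E)-2-(hydroxymethyl)-3-{(1S,6R)-3-[(methoxymethoxy)methyl]-6-(propan-2-yl)cyclohex-2-en-1-yl}prop-2-enoate | CC(C)[C@H]1CCC(COCOC)=C[C@H]1/C=C(\CO)C(=O)OC | intermediate
30 | methyl (2E)-2-(hydroxymethyl)-3-[(1S,6R)-3-(hydroxymethyl)-6-(propan-2-yl)cyclohex-2-en-1-yl]prop-2-enoate | CC(C)[C@H]1CCC(CO)=C[C@H]1/C=C(\CO)C(=O)OC | intermediate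
31 | (2E)-2-(hydroxymethyl)-3-[(1S,6R)-3-(hydroxymethyl)-6-(propan-2-yl)cyclohex-2-en-1-yl]prop-2-enoic acid (half A) | CC(C)[C@H]1CCC(CO)=C[C@H]1/C=C(\CO)C(=O)O | intermediate
32 | tert-butyl ester of the target (name as in step 19) | CC(C)[C@H]1CCC(CO)=C[C@H]1/C=C(\CO)C(=O)OC[C@@]1(O)CC[C@@H](C(C)C)[C@@H]2C=C(C(=O)OC(C)(C)C)COC(=O)[C@@H]21 | intermediate
33 | CNP0361406.7 (name as in step 20) | CC(C)[C@H]1CCC(CO)=C[C@H]1/C=C(\CO)C(=O)OC[C@@]1(O)CC[C@@H](C(C)C)[C@@H]2C=C(C(=O)O)COC(=O)[C@@H]21 | target

## Step count and risk

Total step count: 20 (steps 1–20, including the two reagent preparations, steps 7 and 15). Longest linear sequence: 11 steps (9–14, 16–20).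

**Step 8 (proposed new method).** The oxa-Michael addition may simply reverse without ring closure, because a carboxylate is a weak donor and a good leaving group; polymerisation of 15 or intermolecular olefination could then take over. The fallback sets out from 11 and comes back at 17 with known reactions. The hydroxymethyl phosphonate 14 is isolated and silylated (t-BuMe2SiCl, imidazole) to tert-butyl 3-[(tert-butyldimethylsilyl)oxy]-2-(diethoxyphosphoryl)propanoate F1. Intermolecular Horner–Wadsworth–Emmons olefination of 11 with F1 (NaH, 2 equiv, THF) should give the (E)-silyloxymethyl enoate acid F2 after separation of the geometric isomer. Bu4NF/AcOH frees the hydroxy acid F3, and Shiina macrolactonisation (2-methyl-6-nitrobenzoic anhydride, DMAP, Et3N, high dilution) closes the seven-membered lactone 17.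

**Step 3 (key step).** Facial discrimination in the first bond formation rests on one adjacent stereocentre in a twisted triplet and may be insufficient; head-to-tail addition and base-promoted migration of the exocyclic double bond during epimerisation are further risks. The fallback sets out from 4 and comes back at 11 by a polar, ground-state cyclobutene synthesis whose first bond forms in a Michael sense anti to the isopropyl group. A CuCl2/AgSbF6-catalysed Ficini [2+2] cycloaddition of 4 with N-ethynyl-N,4-dimethylbenzenesulfonamide gives the cis-fused amido-cyclobutene F4. Corey–Chaykovsky epoxidation as in step 4 gives the spiro-oxirane F5. Ozonolysis of the enamide double bond gives the N-acyl sulfonamide aldehyde F6, and LiOH in aqueous THF hydrolyses the activated amide to 11.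

**Step 16.** Attack of the branched nitronate on the face cis to the isopropyl group may be slow, so that β-hydride elimination to a diene, attack at the tertiary terminus C10′ or O-allylation competes. The fallback sets out from 23 and comes back at 29 with an inversion/inversion-free sequence instead of double inversion. Mitsunobu reaction of 23 (4-nitrobenzoic acid, PPh3, diisopropyl azodicarboxylate) gives the trans (1R,6R)-4-nitrobenzoate F7. Allyl–alkenyl Stille coupling (Pd2(dba)3, LiCl, DMF) with methyl (2E)-2-(hydroxymethyl)-3-(tributylstannyl)prop-2-enoate F8 (from methyl propiolate by stannylcupration and trapping with formaldehyde) proceeds with net inversion and delivers the whole side chain cis to the isopropyl group, giving 29 directly.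

**Step 19.** Opening of the hindered oxirane may be slow, and base-induced β-elimination from C1 (oxirane to allylic alcohol) or epimerisation at C1 may compete. The fallback sets out from 17 and 31 and comes back at 32 by classical acylation. Dilute HClO4 in aqueous THF opens 17 to the diol lactone F9. Acid 31 is converted into its bis(tert-butyldimethylsilyl) ether acid F10 (t-BuMe2SiCl, imidazole; then K2CO3, MeOH to cleave the silyl ester). Yamaguchi esterification of the primary hydroxyl of F9 with F10 gives the bis-silylated coupled ester F11, and HF·pyridine removes the silyl ethers to give 32.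

## Further compounds

F1 | step 8 | tert-butyl 3-[(tert-butyldimethylsilyl)oxy]-2-(diethoxyphosphoryl)propanoate | CCOP(=O)(OCC)C(CO[Si](C)(C)C(C)(C)C)C(=O)OC(C)(C)C
F2 | step 8 | (3R,4S,5R,6S)-5-[(1E)-3-tert-butoxy-2-{[(tert-butyldimethylsilyl)oxy]methyl}-3-oxoprop-1-en-1-yl]-6-(propan-2-yl)-1-oxaspiro[2.5]octane-4-carboxylic acid | C1O[C@@]12CC[C@@H](C(C)C)[C@H](/C=C(\CO[Si](C)(C)C(C)(C)C)C(=O)OC(C)(C)C)[C@@H]2C(=O)O
F3 | step 8 | (3R,4S,5R,6S)-5-[(1E)-3-tert-butoxy-2-(hydroxymethyl)-3-oxoprop-1-en-1-yl]-6-(propan-2-yl)-1-oxaspiro[2.5]octane-4-carboxylic acid | C1O[C@@]12CC[C@@H](C(C)C)[C@H](/C=C(\CO)C(=O)OC(C)(C)C)[C@@H]2C(=O)O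
F4 | step 3 | N,4-dimethyl-N-[(1R,5S,6R)-2-oxo-5-(propan-2-yl)bicyclo[4.2.0]oct-7-en-8-yl]benzenesulfonamide (cis-fused, anti to isopropyl) | O=C1CC[C@@H](C(C)C)[C@@H]2C=C(N(C)S(=O)(=O)c3ccc(C)cc3)[C@@H]21
F5 | step 3 | spiro-oxirane of F4 at the ketone carbon (oxirane oxygen cis to the cyclobutene) | C1O[C@@]12CC[C@@H](C(C)C)[C@@H]3C=C(N(C)S(=O)(=O)c4ccc(C)cc4)[C@@H]32
F6 | step 3 | (3R,4S,5S,6S)-5-formyl-N-methyl-N-(4-methylbenzenesulfonyl)-6-(propan-2-yl)-1-oxaspiro[2.5]octane-4-carboxamide | C1O[C@@]12CC[C@@H](C(C)C)[C@H](C=O)[C@@H]2C(=O)N(C)S(=O)(=O)c3ccc(C)cc3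
F7 | step 16 | (1R,6R)-3-[(methoxymethoxy)methyl]-6-(propan-2-yl)cyclohex-2-en-1-yl 4-nitrobenzoate | CC(C)[C@H]1CCC(COCOC)=C[C@@H]1OC(=O)c2ccc(cc2)[N+](=O)[O-]
F8 | step 16 | methyl (2E)-2-(hydroxymethyl)-3-(tributylstannyl)prop-2-enoate | CCCC[Sn](CCCC)(CCCC)/C=C(\CO)C(=O)OC
F9 | step 19 | tert-butyl (5aR,6S,9R,9aS)-9-hydroxy-9-(hydroxymethyl)-1-oxo-6-(propan-2-yl)-1,3,5a,6,7,8,9,9a-octahydro-2-benzoxepine-4-carboxylate | OC[C@@]1(O)CC[C@@H](C(C)C)[C@@H]2C=C(C(=O)OC(C)(C)C)COC(=O)[C@@H]21
F10 | step 19 | (2E)-2-{[(tert-butyldimethylsilyl)oxy]methyl}-3-[(1S,6R)-3-{[(tert-butyldimethylsilyl)oxy]methyl}-6-(propan-2-yl)cyclohex-2-en-1-yl]prop-2-enoic acid | CC(C)[C@H]1CCC(CO[Si](C)(C)C(C)(C)C)=C[C@H]1/C=C(\CO[Si](C)(C)C(C)(C)C)C(=O)O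
F11 | step 19 | bis(tert-butyldimethylsilyl) ether of 32 | CC(C)[C@H]1CCC(CO[Si](C)(C)C(C)(C)C)=C[C@H]1/C=C(\CO[Si](C)(C)C(C)(C)C)C(=O)OC[C@@]1(O)CC[C@@H](C(C)C)[C@@H]2C=C(C(=O)OC(C)(C)C)COC(=O)[C@@H]21
A1 | alternative 1 | tert-butyl (5aR,6S)-1,9-dioxo-6-(propan-2-yl)-1,3,5a,6,7,8,9,9a-octahydro-2-benzoxepine-4-carboxylate (C9a labile) | O=C1CC[C@@H](C(C)C)[C@@H]2C=C(C(=O)OC(C)(C)C)COC(=O)C21
A2 | alternative 2 | cis-fused cadinane-type β,γ-unsaturated ketone with C10 spiro-oxirane (carbocycle C1–C2(=O)–C3H2–C4(CO2tBu)=C5H–C6) | C1O[C@@]12CC[C@@H](C(C)C)[C@@H]3C=C(C(=O)OC(C)(C)C)CC(=O)[C@@H]32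
A3 | alternative 3 | isoxazoline from intramolecular nitrile oxide cycloaddition (oxygen on C10, C2=N, C14 O-silyl, methyl ester) | CC(C)(C)[Si](C)(C)OC[C@]12CC[C@@H](C(C)C)[C@@H]3C=C(C(=O)OC)CC(=NO1)[C@@H]32
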